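The route rests on reading the epoxide carbons of ring E, C1' (which bears the trans-butenone chain) and C5', as the ring alkene of a 1-vinylcycloheptene. Ring E therefore opens at C1'=C5' and the chain at C2'=C3'. In one ruthenium-catalysed operation the 2-methylbut-3-ynyl arm on C8' and the allyl arm on C7', held cis on lactone D, are joined to close ring E, and the new vinyl group is capped with methyl vinyl ketone. The precursor is an enyne that already holds rings A to D. It arises from a Diels–Alder union of two mirror-image α-methylene lactones made by one allylboration. A reagent-controlled epoxidation finishes the target.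

Key step: step 12

Labels: xanthanolide numbering is used, C1–C15 for the A/B/C half and primed numbers for the D/E half (C11' is the spiro carbon, C13' the ring C methylene); β is the face of the seven-membered ring B that carries O8, C11 and the C10 methyl group; C7/C8/C10 (R,R,S) and C7'/C8'/C10' (S,S,R) are mirror images, so the two halves come from enantiomeric series.
Assumption: (S)-DTBM-SEGPHOS is taken to give the (3R)-aldehyde and (R)-TRIP to direct Re-face allylboration as in the parent reaction; both antipodes of both catalysts are used, so a reversed sense is corrected by exchanging them between the two series.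

Step 1
Reactants: 1 allylmagnesium bromide; 2 methyl propiolate; 3 2-(iodomethyl)-4,4,5,5-tetramethyl-1,3,2-dioxaborolane
Product: 6 methyl (2E)-2-[(4,4,5,5-tetramethyl-1,3,2-dioxaborolan-2-yl)methyl]hexa-2,5-dienoate, via allylcopper 4 (not isolated), via alkenylcopper 5 (not isolated)
Conditions: 1, CuBr·SMe2, THF, −78 °C; 2, −78 °C; HMPA, 3, −78 to 0 °C
Reagents that add atoms: none
Why: Syn carbocupration of the propiolate places the allyl group and copper on the same side of the new alkene, and the alkenylcopper, configurationally stable in the cold, is alkylated by the iodomethylboronate with retention, so the allyl CH2 ends cis to CH2B (carbocupration with electrophilic trapping).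

Step 2
Reactants: 7 (E)-but-2-enal; 8 ethynyltriisopropylsilane
Product: 9 (3R)-3-methyl-5-(triisopropylsilyl)pent-4-ynal
Conditions: [Rh(OAc)(C2H4)2]2 (2.5 mol %), (S)-DTBM-SEGPHOS (5.5 mol %), MeOH, 40 °C
Reagents that add atoms: none
Why: Rhodium-catalysed asymmetric conjugate alkynylation of an enal, in which the bulky silyl group keeps the alkyne from dimerising and the chiral bisphosphine on the alkynylrhodium species selects the enal face and so sets C10' as R.

Step 3
Reactants: 7 (E)-but-2-enal; 8 ethynyltriisopropylsilane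
Product: 10 (3S)-3-methyl-5-(triisopropylsilyl)pent-4-ynal
Conditions: [Rh(OAc)(C2H4)2]2 (2.5 mol %), (R)-DTBM-SEGPHOS (5.5 mol %), MeOH, 40 °C
Reagents that add atoms: none
Why: The same rhodium-catalysed conjugate alkynylation with the mirror-image ligand gives the antipode and sets C10 as S.

Step 4
Reactants: 9 (3R)-aldehyde; 6 allylboronate
Product: 12 (4S,5S)-3-methylidene-4-(prop-2-enyl)-5-[(2R)-2-methyl-4-(triisopropylsilyl)but-3-ynyl]oxolan-2-one, via homoallyl borate 11 (not isolated)
Conditions: (R)-TRIP (10 mol %), 4 Å MS, toluene, 0 °C to rt; then p-TsOH·H2O (cat.), rt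
Reagents that add atoms: none
Why: Chiral-phosphoric-acid-catalysed allylboration through a closed chair (Zimmerman–Traxler) transition state followed by lactonisation, in which the substituent cis to CH2B sits axial and gives the syn adduct (C7'/C8' cis), the catalyst directs attack to the Re face of the aldehyde (8'S, hence 7'S) whatever the remote C10' centre, and the borate oxygen closes onto the ester.

Step 5
Reactants: 12 silylated lactone (S,S,R series)
Product: 14 (4S,5S)-3-methylidene-4-(prop-2-enyl)-5-[(2R)-2-methylbut-3-ynyl]oxolan-2-one, via silver acetylide 13 (not isolated)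
Conditions: AgF (1.5 equiv), MeCN, rt, dark; then 1 M HCl
Reagents that add atoms: none
Why: Silver-fluoride-mediated alkyne desilylation cleaves the C(sp)–Si bond under neutral conditions through the silver acetylide, which acid protonates, so the base-sensitive α-methylene lactone never meets a basic fluoride source.

Step 6
Reactants: 10 (3S)-aldehyde; 6 allylboronate
Product: 16 (4R,5R)-3-methylidene-4-(prop-2-enyl)-5-[(2S)-2-methyl-4-(triisopropylsilyl)but-3-ynyl]oxolan-2-one, via homoallyl borate 15 (not isolated)
Conditions: (S)-TRIP (10 mol %), 4 Å MS, toluene, 0 °C to rt; then p-TsOH·H2O (cat.), rt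
Reagents that add atoms: none
Why: The same phosphoric-acid-catalysed allylboration and lactonisation with the antipodal catalyst attacks the Si face of the aldehyde through the same chair and sets C7 and C8 as R,R with the two arms cis.

Step 7
Reactants: 16 silylated lactone (R,R,S series)
Product: 18 (4R,5R)-3-methylidene-4-(prop-2-enyl)-5-[(2S)-2-methylbut-3-ynyl]oxolan-2-one, via silver acetylide 17 (not isolated)
Conditions: AgF (1.5 equiv), MeCN, rt, dark; then 1 M HCl
Reagents that add atoms: none
Why: Neutral silver-fluoride alkyne desilylation as in step 5 frees the terminal alkyne without touching the methylene lactone or any stereocentre.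

Step 8
Reactants: 18 enyne lactone (R,R,S series)
Product: 19 (3S,4R,5R)-3-[(phenylsulfonyl)methyl]-4-(prop-2-enyl)-5-[(2S)-2-methylbut-3-ynyl]oxolan-2-one
Conditions: PhSO2Na (1.2 equiv), AcOH, EtOH–H2O, rt
Reagents that add atoms: sodium benzenesulfinate, [Na+].[O-]S(=O)c1ccccc1
Why: In this sulfa-Michael addition the soft sulfinate adds only to C13 of the methylene lactone and the enol is protonated at C11 from the face opposite the two cis arms (11S, CH2SO2Ph cis to the arms), which removes the dienophile of this half in a form that base can undo later.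

Step 9
Reactants: 19 masked enyne lactone; 20 methyl vinyl ketone
Product: 22 masked dienone with rings A and B (7R,8R,10S,11S), via vinylcycloheptene 21 (not isolated)
Conditions: second-generation Hoveyda–Grubbs catalyst RuCl2(H2IMes)(=CH-C6H4-2-OiPr) (10 mol %), 20 (5 equiv), CH2Cl2 (0.01 M), 40 °C
Reagents that add atoms: none
Why: Domino ring-closing enyne metathesis and cross-metathesis on the simple lactone, in which the carbene loads on the allyl group, closes seven-membered ring B onto the alkyne in the exo mode and the vinyl group of 21 is capped by methyl vinyl ketone with E geometry, while no stereocentre changes and the sulfone is inert to ruthenium carbenes.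

Step 10
Reactants: 22 masked dienone; 14 enyne lactone (S,S,R series)
Product: 23 Diels–Alder adduct with rings A to D (3S,5S,11'R; lactone A masked)
Conditions: 14 (3 equiv), BHT (cat.), toluene (2 M), 110 °C, sealed tube
Reagents that add atoms: none
Why: Thermal Diels–Alder reaction with the ortho orientation (C3–C11' and C5–C13'), in which 14 is attacked on the lactone D face anti to its two cis arms in the carbonyl-exo mode usual for α-methylene lactones (sets C11'), ring B, whose sp3 C11 with its inward CH2SO2Ph group can only sit equatorial on C7 with the C10 methyl axial, hides the α face of C5 behind C7–C9 so that C13' bonds to the β face (sets C5, C3 being transient), and the sulfone keeps 22 from acting as its own dienophile.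

Step 11
Reactants: 23 Diels–Alder adduct
Product: 26 enyne precursor with rings A to D complete (1S hydroxy enone), via methylene lactone adduct 24 (not isolated), via C1 hydroperoxide 25 (not isolated)
Conditions: DBU (3 equiv), O2 (1 atm), P(OEt)3 (2 equiv), MeCN, 0 °C to rt
Reagents that add atoms: dioxygen, O=O
Why: E1cB loss of sulfinate restores the C11=C13 methylene, and the doubly activated C3–H gives the extended enolate, which takes up O2 at the γ carbon C1 anti to the axial H5 so that ring C passes directly into the half-chair with C6, C10 and C7' equatorial (1S, trans B/C fusion), the hydroperoxide being reduced in situ by the phosphite (dienolate γ-autoxidation).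

Step 12
Reactants: 26 enyne precursor; 20 methyl vinyl ketone
Product: 28 des-epoxy target (ring E dienone), via vinylcycloheptene 27 (not isolated)
Conditions: second-generation Hoveyda–Grubbs catalyst RuCl2(H2IMes)(=CH-C6H4-2-OiPr) (10 mol %, two portions), 20 (10 equiv), CH2Cl2 (0.005 M), 40 °C
Reagents that add atoms: none
Why: This is a domino ring-closing enyne metathesis and cross-metathesis, a sequence established for 1-(3-oxobutenyl)cycloalkenes. The ruthenium carbene first exchanges with the only monosubstituted alkene, the allyl group on C7', and the resulting alkylidene adds across the C1'≡C2' alkyne in the exo mode, which closes seven-membered ring E through the new C1'=C5' bond and leaves a vinyl carbene at C2' that is released as 1-vinylcycloheptene 27. The vinyl group of 27 then undergoes cross-metathesis with the excess methyl vinyl ketone, with loss of ethene, to form C2'=C3'. No stereocentre is created, C7', C8' and C10' are untouched, and the E geometry follows from the reversible, thermodynamically controlled cross-metathesis with an electron-poor partner. Chemoselectivity rests on the substrate: the two arms are held cis on lactone D within reach of each other, whereas the C11=C13 methylene lactone (1,1-disubstituted, electron-poor) and the C2=C3 enone (trisubstituted, next to quaternary C11') do not load the catalyst, and the tertiary C1 hydroxyl needs no protection. High dilution and the chelating isopropoxybenzylidene catalyst, which tolerates enones, keep dimerisation and catalyst loss low.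

Step 13
Reactants: 28 des-epoxy target
Product: 29 target CNP0177598.2 (1'R,5'R epoxide)
Conditions: D-fructose-derived Shi ketone (30 mol %), Oxone (2KHSO5·KHSO4·K2SO4), K2CO3, Bu4NHSO4, Na2B4O7–Na2EDTA buffer, MeCN–CH2(OMe)2, 0 °C
Reagents that add atoms: potassium peroxymonosulfate KHSO5 (active salt of Oxone), [K+].[O-]S(=O)(=O)OO
Why: In this Shi epoxidation the electrophilic dioxirane picks C1'=C5', the only alkene not directly attached to a carbonyl group, and the D-fructose-derived ketone, which turns 1-substituted cycloalkenes into their (R,R)-epoxides, delivers oxygen under reagent control to the face opposite O8' and C11' (1'R,5'R).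

Compound list
1 | allylmagnesium bromide | C=CC[Mg]Br | starting material
2 | methyl propiolate | C#CC(=O)OC | starting material
3 | 2-(iodomethyl)-4,4,5,5-tetramethyl-1,3,2-dioxaborolane | ICB1OC(C)(C)C(C)(C)O1 | starting material
4 | allylcopper | C=CC[Cu] | intermediate
5 | methyl (2Z)-2-cupriohexa-2,5-dienoate (copper cis to the allyl CH2) | COC(=O)/C([Cu])=C/CC=C | intermediate
6 | methyl (2E)-2-[(4,4,5,5-tetramethyl-1,3,2-dioxaborolan-2-yl)methyl]hexa-2,5-dienoate (allyl CH2 cis to CH2B) | COC(=O)/C(CB1OC(C)(C)C(C)(C)O1)=C/CC=C | intermediate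
7 | (E)-but-2-enal | C/C=C/C=O | starting material
8 | ethynyltriisopropylsilane | C#C[Si](C(C)C)(C(C)C)C(C)C | starting material
9 | (3R)-3-methyl-5-(triisopropylsilyl)pent-4-ynal | O=CC[C@@H](C)C#C[Si](C(C)C)(C(C)C)C(C)C | intermediate
10 | (3S)-3-methyl-5-(triisopropylsilyl)pent-4-ynal | O=CC[C@H](C)C#C[Si](C(C)C)(C(C)C)C(C)C | intermediate
11 | syn homoallyl pinacol borate of the S,S,R series (open hydroxy ester as its O-Bpin derivative) | C=C(C(=O)OC)[C@H](CC=C)[C@H](C[C@@H](C)C#C[Si](C(C)C)(C(C)C)C(C)C)OB1OC(C)(C)C(C)(C)O1 | intermediate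
12 | (4S,5S)-3-methylidene-4-(prop-2-enyl)-5-[(2R)-2-methyl-4-(triisopropylsilyl)but-3-ynyl]oxolan-2-one (arms cis) | C=C1C(=O)O[C@@H](C[C@@H](C)C#C[Si](C(C)C)(C(C)C)C(C)C)[C@H]1CC=C | intermediate
13 | silver acetylide of 14 | C=C1C(=O)O[C@@H](C[C@@H](C)C#C[Ag])[C@H]1CC=C | intermediate
14 | (4S,5S)-3-methylidene-4-(prop-2-enyl)-5-[(2R)-2-methylbut-3-ynyl]oxolan-2-one (future lactone D with both arms) | C=C1C(=O)O[C@@H](C[C@@H](C)C#C)[C@H]1CC=C | intermediate
15 | syn homoallyl pinacol borate of the R,R,S series | C=C(C(=O)OC)[C@@H](CC=C)[C@@H](C[C@H](C)C#C[Si](C(C)C)(C(C)C)C(C)C)OB1OC(C)(C)C(C)(C)O1 | intermediate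
16 | (4R,5R)-3-methylidene-4-(prop-2-enyl)-5-[(2S)-2-methyl-4-(triisopropylsilyl)but-3-ynyl]oxolan-2-one | C=C1C(=O)O[C@H](C[C@H](C)C#C[Si](C(C)C)(C(C)C)C(C)C)[C@@H]1CC=C | intermediate
17 | silver acetylide of 18 | C=C1C(=O)O[C@H](C[C@H](C)C#C[Ag])[C@@H]1CC=C | intermediate
18 | (4R,5R)-3-methylidene-4-(prop-2-enyl)-5-[(2S)-2-methylbut-3-ynyl]oxolan-2-one | C=C1C(=O)O[C@H](C[C@H](C)C#C)[C@@H]1CC=C | intermediate
19 | (3S,4R,5R)-3-[(phenylsulfonyl)methyl]-4-(prop-2-enyl)-5-[(2S)-2-methylbut-3-ynyl]oxolan-2-one (all three substituents cis) | O=S(=O)(c1ccccc1)C[C@@H]1C(=O)O[C@H](C[C@H](C)C#C)[C@@H]1CC=C | intermediate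
20 | methyl vinyl ketone | C=CC(C)=O | starting material
21 | (3S,3aR,7S,8aR)-6-ethenyl-7-methyl-3-[(phenylsulfonyl)methyl]-3,3a,4,7,8,8a-hexahydrocyclohepta[b]furan-2-one | O=S(=O)(c1ccccc1)C[C@@H]1C(=O)O[C@@H]2C[C@H](C)C(C=C)=CC[C@H]12 | intermediate
22 | (3S,3aR,7S,8aR)-7-methyl-6-[(1E)-3-oxobut-1-enyl]-3-[(phenylsulfonyl)methyl]-3,3a,4,7,8,8a-hexahydrocyclohepta[b]furan-2-one (rings A and B; 7R,8R,10S,11S) | O=S(=O)(c1ccccc1)C[C@@H]1C(=O)O[C@@H]2C[C@H](C)C(/C=C/C(C)=O)=CC[C@H]12 | intermediate
23 | Diels–Alder adduct: lactone A with 13-SO2Ph (11S), ring C cyclohexene C1=C2, 3-acetyl (3S), H5 α (5S), spiro C11' (R) with C12'=O cis to H5, lactone D with cis 7'-allyl and 8'-[(2R)-2-methylbut-3-ynyl] arms; 7R,8R,10S,7'S,8'S,10'R | O=S(=O)(c1ccccc1)C[C@@H]1C(=O)O[C@@H]2C[C@H](C)C3=C[C@H](C(C)=O)[C@]4(C[C@@H]3C[C@H]12)C(=O)O[C@@H](C[C@@H](C)C#C)[C@H]4CC=C | intermediate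
24 | adduct 23 after loss of sulfinate (C11=C13 methylene lactone A restored, C1=C2 alkene, 3S) | C=C1C(=O)O[C@@H]2C[C@H](C)C3=C[C@H](C(C)=O)[C@]4(C[C@@H]3C[C@H]12)C(=O)O[C@@H](C[C@@H](C)C#C)[C@H]4CC=C | intermediate
25 | 1β-hydroperoxide of the C2=C3 enone (1S) | C=C1C(=O)O[C@@H]2C[C@H](C)[C@@]3(OO)C=C(C(C)=O)[C@]4(C[C@@H]3C[C@H]12)C(=O)O[C@@H](C[C@@H](C)C#C)[C@H]4CC=C | intermediate
26 | enyne precursor, rings A to D complete: 1β-hydroxy (1S), 3-acetyl C2=C3 enone, trans B/C fusion (5S), spiro C11' (R), cis allyl and 2-methylbut-3-ynyl arms on lactone D | C=C1C(=O)O[C@@H]2C[C@H](C)[C@@]3(O)C=C(C(C)=O)[C@]4(C[C@@H]3C[C@H]12)C(=O)O[C@@H](C[C@@H](C)C#C)[C@H]4CC=C | intermediate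
27 | pentacycle with ring E closed as 1'-vinylcycloheptene (C1'=C5', C2'=CH2) | C=C1C(=O)O[C@@H]2C[C@H](C)[C@@]3(O)C=C(C(C)=O)[C@]4(C[C@@H]3C[C@H]12)C(=O)O[C@H]1C[C@@H](C)C(C=C)=CC[C@H]14 | intermediate
28 | des-epoxy target: ring E dienone with (E)-3-oxobut-1-enyl on C1' | C=C1C(=O)O[C@@H]2C[C@H](C)[C@@]3(O)C=C(C(C)=O)[C@]4(C[C@@H]3C[C@H]12)C(=O)O[C@H]1C[C@@H](C)C(/C=C/C(C)=O)=CC[C@H]14 | intermediate
29 | CNP0177598.2: 1'R,5'R epoxide on the ring E face opposite lactone D | C=C1C(=O)O[C@@H]2C[C@H](C)[C@@]3(O)C=C(C(C)=O)[C@]4(C[C@@H]3C[C@H]12)C(=O)O[C@H]1C[C@@H](C)[C@]2(/C=C/C(C)=O)O[C@@H]2C[C@H]14 | target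

Total step count: 13. Longest linear sequence: 9 steps (1, 6, 7, 8, 9, 10, 11, 12, 13).

Steps most likely to fail

Step 10. Two electron-poor partners combine slowly, the dienophile may polymerise on long heating, and control of the ring B face may erode at 110 °C. Fallback: setting out from 22, the ketone is reduced under Luche conditions (NaBH4, CeCl3·7H2O, MeOH, −40 °C) to the C4-epimeric allylic alcohol F1. This is silylated (TBSCl, imidazole, DMF) to the electron-rich silyl ether diene F2. A normal-electron-demand Diels–Alder reaction with 14 activated by Et2AlCl (CH2Cl2, −40 to 0 °C) then gives the silyl ether adduct F3. HF·pyridine frees the carbinol adduct F4, and Dess–Martin oxidation comes back to the route at 23.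

Step 11. Oxygen may be captured at C3 instead of C1 or on the wrong face of C1. The hydroperoxide may also over-oxidise the enones under base. Fallback: setting out from 23, a Shi epoxidation with the D-fructose-derived ketone (Oxone, K2CO3, buffered MeCN–CH2(OMe)2, 0 °C) attacks the only unactivated trisubstituted alkene, C1=C2. Under reagent control it delivers oxygen to the β face and gives the β-epoxy ketone F5. DBU (CH2Cl2, 0 °C) then opens the epoxide from C3 by E1cB and expels the sulfinate in the same flask, which comes back to the route at 26.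

Step 12. The carbene may start at the alkyne and close the ring in the endo mode, may be held by chelation to the C1 hydroxyl or the enone, or may stop at the vinyl stage because cross-metathesis with the electron-poor ketone is slow. Fallback: setting out from 26, ring closure alone is run under ethene (1 atm) with the second-generation Grubbs catalyst RuCl2(H2IMes)(PCy3)(=CHPh) in CH2Cl2, and 27 is isolated. Its terminal vinyl C=C, the least hindered and most electron-rich alkene, is cleaved (OsO4 cat., NaIO4, 2,6-lutidine, dioxane–water) to the cycloheptene carbaldehyde F6. Wittig olefination with Ph3P=CHC(O)CH3 (toluene, 60 °C) installs the E-enone and comes back to the route at 28.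

Further compounds
F1 | step 10 | allylic alcohol from 22 (C4 epimers, centre removed later) | O=S(=O)(c1ccccc1)C[C@@H]1C(=O)O[C@@H]2C[C@H](C)C(/C=C/C(C)O)=CC[C@H]12
F2 | step 10 | tert-butyldimethylsilyl ether diene | O=S(=O)(c1ccccc1)C[C@@H]1C(=O)O[C@@H]2C[C@H](C)C(/C=C/C(C)O[Si](C)(C)C(C)(C)C)=CC[C@H]12
F3 | step 10 | silyl ether Diels–Alder adduct | O=S(=O)(c1ccccc1)C[C@@H]1C(=O)O[C@@H]2C[C@H](C)C3=C[C@H](C(C)O[Si](C)(C)C(C)(C)C)[C@]4(C[C@@H]3C[C@H]12)C(=O)O[C@@H](C[C@@H](C)C#C)[C@H]4CC=C
F4 | step 10 | carbinol adduct | O=S(=O)(c1ccccc1)C[C@@H]1C(=O)O[C@@H]2C[C@H](C)C3=C[C@H](C(C)O)[C@]4(C[C@@H]3C[C@H]12)C(=O)O[C@@H](C[C@@H](C)C#C)[C@H]4CC=C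
F5 | step 11 | 1β,2β-epoxy ketone of 23 (1S,2R) | O=S(=O)(c1ccccc1)C[C@@H]1C(=O)O[C@@H]2C[C@H](C)[C@@]3(O5)[C@H]5[C@H](C(C)=O)[C@]4(C[C@@H]3C[C@H]12)C(=O)O[C@@H](C[C@@H](C)C#C)[C@H]4CC=C
F6 | step 12 | ring E cycloheptene-1'-carbaldehyde | C=C1C(=O)O[C@@H]2C[C@H](C)[C@@]3(O)C=C(C(C)=O)[C@]4(C[C@@H]3C[C@H]12)C(=O)O[C@H]1C[C@@H](C)C(C=O)=CC[C@H]14
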